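All constants come from no measurement; the run is a simulation.

We compare the rate at which target is made with the rates at which it is lost, and ask which change lifts the target at the end of this flask.

substrate 47 mM; reagent in the second phase 47.0 mM; time 1.5 h; volume of the second phase over the first 1.0

    reagent in the reaction phase ⇌ reagent in the second phase, rate k1*([reagent in the reaction phase] - [reagent in the second phase]/K1) per volume of the first phase (K1 = 0.46, k1 = 0.039 /min)
    substrate + target → side product (k2 = 0.42 /M/min)
    2 reagent in the reaction phase → self-condensation product (k3 = 0.021 /M/min)
    substrate + reagent in the reaction phase → target (k4 = 0.13 /M/min)
    reagent in the reaction phase + target → over-reacted product (k5 = 0.18 /M/min)

1. amount of target at 1.5 h, in percent of the substrate charged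
2. the change that raises the amount of target at 1.5 h, in percent of the substrate charged most ("none" if none brings more than 2 percentage points) (red / ochre / none)
3. amount of target at 1.5 h, in percent of the substrate charged, after ochre

- in percentages every species weighs as the substrate in it: one side product counts as two
- a step written with two of one species runs at k times the square of its concentration and takes two of it each time
- in the second phase: reagent in the second phase; everything else is in the first
- charges count per volume of the first phase; a concentration in a rate is the amount of a species over the volume of its own phase; every rate counts per litre of the first phase
- run time (flask): 1.5 h

- red: doubling the transfer coefficient of step 1, all else as stated
- ochre: doubling the amount of reagent in the second phase, all else as stated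

Turn the choice round first. For red to win, transfer must lag behind the reaction, so the run must hold about one transfer lifetime or fewer. The lifetime is 8.08 min, and the run holds 11.1 of them, far more than one, so transfer is not the rate-limiting step. With nothing consumed, reagent in the reaction phase stands at 32.2 mM once the two phases have shared it out.

We carry the ceiling of target: the quasi-steady concentration at which making equals using, that is, the making rate over the sum of the loss constant times c(substrate) and the over-reaction constant times c(reagent in the reaction phase). Against substrate as charged, the run holds 1.78 target lifetimes, so we take the ceiling at the end, by a rough hand reckoning. As an assumption, we let substrate fall first-order with the reagent held at that shared-out value, which gives 32.2 mM. We then charge the same amount against the reagent, which puts c(reagent in the reaction phase) at 22.1 mM. The ceiling is then 5.29 mM, or 11.2%.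

The transfer coefficient does not enter the ceiling, so red leaves this figure as it is. For ochre, the same steps give 22.1 mM and 47.3 mM, hence 16.3%. Our choice is ochre.

The forecast gives 10.7%, a little below ours, then ochre and 16.3%, holding that “doubling the reagent raises that plateau by about half”.

The simulation gives 10.5%, ochre as the best change with a gain of 5.6 percentage points against 0.11 points for red, and 16.1%. At the asked time this flask makes target 1.05 times as fast as it uses it, each step taken net, and its 4.95 mM stands just under our ceiling of 5.29 mM. In the neighbour flask with 120 mM of substrate, the end readings put the ceiling at 3.42% of the charge, and its target stood higher than that, at 4.05%.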